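Numbering used throughout: lactone O1, C2 (C=O), C3, C4, C5; C6 = exocyclic CH bearing ring A (3-hydroxy-4,5-dimethoxyphenyl); C7 = CH2 on C4 bearing ring B (4-hydroxy-3-methoxyphenyl).
Cuts: O1–C2 (lactone, back to a methyl ester and a C5 alcohol); C7–H (back to a benzylic C7–O bond); C4–C5 together with that C7–O bond (two formaldehyde units taken out of a 1,3-dioxane, leaving a C4=C7 styrene); C4=C7 (olefination); C3–C6 (Morita–Baylis–Hillman reaction).
Forward: ring A aldehyde and methyl acrylate give the C6–C3(CO2Me)–C4 unit, the ring B aldehyde is joined at C4=C7 to give an open-chain dienoate, a temporary 1,3-dioxane closes across C4=C7, hydride then opens it at C7 and the lactone ring closes last.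
Enabling feature: C5 is a lone CH2–O carbon on C4 and ring B carries an oxygen para to C7, so the C4=C7 styrene can take formaldehyde at C4 while ring B carries the charge at C7; the same para oxygen later lets C7–O be exchanged for C7–H.
Stereochemistry: C4 (R) comes from the chiral acid in the Prins step and is not a reacting centre afterwards; the E geometry at C3=C6 comes from the Z allylic bromide (aryl trans to ester) and is carried through; the second dioxane centre (C7) is erased.

Key step: step 7

Remark: which antipode of the confined acid gives the (4R,5R)-dioxane cannot be predicted for this substrate; both antipodes are accessible from (R)- or (S)-BINOL, and the one that gives 11 is assumed to be used.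
Abbreviation: TBS = tert-butyldimethylsilyl. Locants C2 to C7 in the Why lines follow the numbering above.

Step 1
Reactants: 1 3-hydroxy-4,5-dimethoxybenzaldehyde
Product: 2 3-(TBS-oxy)-4,5-dimethoxybenzaldehyde
Conditions: TBSCl, imidazole, DMF, rt
Reagents that add atoms: tert-butyldimethylsilyl chloride, CC(C)(C)[Si](C)(C)Cl
Why: Imidazole-promoted O-silylation of a phenol (silyl ether formation) is routine and masks the ring A hydroxyl for the basic and acidic steps that follow.

Step 2
Reactants: 2 3-(TBS-oxy)-4,5-dimethoxybenzaldehyde; 3 methyl acrylate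
Product: 4 methyl 2-{[3-(TBS-oxy)-4,5-dimethoxyphenyl](hydroxy)methyl}prop-2-enoate (racemic)
Conditions: DABCO (1 equiv), methyl acrylate (5 equiv), MeOH (2 equiv), rt, several days
Reagents that add atoms: none
Why: Morita–Baylis–Hillman reaction, in which the amine adds to the acrylate and the resulting enolate adds to the aldehyde before the amine leaves; the electron-rich aldehyde should react slowly but belongs to a known substrate class, and the racemic carbinol centre is destroyed in step 3.

Step 3
Reactants: 4 methyl 2-{[3-(TBS-oxy)-4,5-dimethoxyphenyl](hydroxy)methyl}prop-2-enoate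
Product: 5 methyl (2Z)-2-(bromomethyl)-3-[3-(TBS-oxy)-4,5-dimethoxyphenyl]prop-2-enoate
Conditions: NBS, Me2S, CH2Cl2, 0 °C (reagent formed first), then 4, 0 °C to rt
Reagents that add atoms: N-bromosuccinimide, O=C1CCC(=O)N1Br
Why: Bromination of a Morita–Baylis–Hillman alcohol with allylic transposition (SN2' displacement after activation of the hydroxyl on sulfur by the Corey–Kim-type reagent) is known to give the 2-(bromomethyl)cinnamate with aryl trans to the ester, the Z isomer, under thermodynamic control.

Step 4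
Reactants: 5 methyl (2Z)-2-(bromomethyl)-3-[3-(TBS-oxy)-4,5-dimethoxyphenyl]prop-2-enoate
Product: 6 methyl (2Z)-2-[(diethoxyphosphoryl)methyl]-3-[3-(TBS-oxy)-4,5-dimethoxyphenyl]prop-2-enoate
Conditions: P(OEt)3 (neat), 100 °C
Reagents that add atoms: triethyl phosphite, CCOP(OCC)OCC
Why: Michaelis–Arbuzov reaction at a primary allylic bromide, which leaves the trisubstituted alkene and its geometry untouched.

Step 5
Reactants: 7 vanillin (4-hydroxy-3-methoxybenzaldehyde)
Product: 8 4-(TBS-oxy)-3-methoxybenzaldehyde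
Conditions: TBSCl, imidazole, DMF, rt
Reagents that add atoms: tert-butyldimethylsilyl chloride, CC(C)(C)[Si](C)(C)Cl
Why: Routine O-silylation of a phenol; the para-silyloxy group keeps ring B electron-rich for the key step.

Step 6
Reactants: 6 methyl (2Z)-2-[(diethoxyphosphoryl)methyl]-3-[3-(TBS-oxy)-4,5-dimethoxyphenyl]prop-2-enoate; 8 4-(TBS-oxy)-3-methoxybenzaldehyde
Product: 9 methyl (2E,3E)-2-{[3-(TBS-oxy)-4,5-dimethoxyphenyl]methylidene}-4-[4-(TBS-oxy)-3-methoxyphenyl]but-3-enoate
Conditions: NaH, THF, 0 °C to rt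
Reagents that add atoms: none
Why: Horner–Wadsworth–Emmons olefination of an aromatic aldehyde with a stabilised allylic phosphonate carbanion should give the E C4=C7 alkene, while the existing C3=C6 alkene keeps aryl trans to the ester (a known way from Morita–Baylis–Hillman phosphonates to 2-arylidene-3-enoates).

Step 7
Reactants: 9 methyl (2E,3E)-2-{[3-(TBS-oxy)-4,5-dimethoxyphenyl]methylidene}-4-[4-(TBS-oxy)-3-methoxyphenyl]but-3-enoate; 10 formaldehyde (two units incorporated, charged as paraformaldehyde)
Product: 11 methyl (2E)-3-[3-(TBS-oxy)-4,5-dimethoxyphenyl]-2-{(4R,5R)-4-[4-(TBS-oxy)-3-methoxyphenyl]-1,3-dioxan-5-yl}prop-2-enoate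
Conditions: (CH2O)n (5 equiv), confined chiral BINOL-derived imidodiphosphorimidate Brønsted acid (N-triflyl, 5 mol %), CHCl3, −20 °C
Reagents that add atoms: none
Why: Proposed new method: inside the chiral anion of the confined acid a protonated formaldehyde dimer (HOCH2–O=CH2+) is attacked by the C4=C7 styrene through C4, so that positive charge grows at C7 where the para-silyloxy ring B stabilises it, and the hydroxyl oxygen of the same dimer bonds to C7 in one asynchronous, suprafacial event. The closest known reaction type is the confined chiral Brønsted acid-catalysed intermolecular Prins reaction of terminal styrenes with paraformaldehyde, which gives 4-aryl-1,3-dioxanes; a 1,2-disubstituted styrene that is part of a dienoate has not been shown in it. The only ring formed, the 1,3-dioxane, closes by C7–O bond formation that completes a formal [4+2] addition of the four-atom C–O–C–O unit to the two alkene carbons. The centre at C4 (C5 of the dioxane, R) is fixed by the alkene face that the catalyst pocket presents to the electrophile, while the centre at C7 (C4 of the dioxane, R) follows from suprafacial addition to the E alkene, which places the aryl group and the acrylate arm trans on the ring. The step needs reaction at C4=C7 and not at C3=C6, C–C bonding at C4 and not at C7, and closure by oxygen before the C7 cation is taken by the ester carbonyl, by ring A or by hetero-Diels–Alder addition across C6 and C7; the first is secured by the ester, which deactivates C3=C6 and is only cross-conjugated to C4=C7, the second by the para oxygen of ring B, the third by the tight ion pair in the confined acid.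

Step 8
Reactants: 11 methyl (2E)-3-[3-(TBS-oxy)-4,5-dimethoxyphenyl]-2-{(4R,5R)-4-[4-(TBS-oxy)-3-methoxyphenyl]-1,3-dioxan-5-yl}prop-2-enoate
Product: 14 (3E,4R)-3-{[3-(TBS-oxy)-4,5-dimethoxyphenyl]methylidene}-4-{[4-(TBS-oxy)-3-methoxyphenyl]methyl}oxolan-2-one, via hemiformal ester 12 (not isolated), via hydroxy ester 13 (not isolated)
Conditions: Et3SiH (20 equiv), CF3CO2H (10 equiv, slow addition), CH2Cl2, −20 °C to rt
Reagents that add atoms: none
Why: Ionic hydrogenation, in which CF3CO2H ionises the benzylic C7–O bond of the acetal with help from the para-silyloxy group of ring B, Et3SiH delivers hydride to C7, the hemiformal left on the C5 oxygen loses formaldehyde and the free C5 hydroxyl closes the five-membered lactone on the methyl ester under the same acid; C4 is not a reacting centre and the conjugated C3=C6 alkene is not protonated, so configuration and geometry should be retained.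

Step 9
Reactants: 14 (3E,4R)-3-{[3-(TBS-oxy)-4,5-dimethoxyphenyl]methylidene}-4-{[4-(TBS-oxy)-3-methoxyphenyl]methyl}oxolan-2-one
Product: 15 (3E,4R)-3-[(3-hydroxy-4,5-dimethoxyphenyl)methylidene]-4-[(4-hydroxy-3-methoxyphenyl)methyl]oxolan-2-one (target)
Conditions: Bu4NF, AcOH, THF, 0 °C
Reagents that add atoms: none
Why: Fluoride-induced cleavage of both aryl silyl ethers (desilylation), buffered with acetic acid so that the medium stays too weakly basic to deprotonate C4, move the double bond or open the lactone.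

Compound list
1 | 3-hydroxy-4,5-dimethoxybenzaldehyde | COc1cc(C=O)cc(O)c1OC | starting material
2 | 3-(tert-butyldimethylsilyloxy)-4,5-dimethoxybenzaldehyde | COc1cc(C=O)cc(O[Si](C)(C)C(C)(C)C)c1OC | intermediate
3 | methyl acrylate | C=CC(=O)OC | starting material
4 | methyl 2-{[3-(tert-butyldimethylsilyloxy)-4,5-dimethoxyphenyl](hydroxy)methyl}prop-2-enoate (racemic) | C=C(C(=O)OC)C(O)c1cc(OC)c(OC)c(O[Si](C)(C)C(C)(C)C)c1 | intermediate
5 | methyl (2Z)-2-(bromomethyl)-3-[3-(tert-butyldimethylsilyloxy)-4,5-dimethoxyphenyl]prop-2-enoate | COC(=O)/C(CBr)=C/c1cc(OC)c(OC)c(O[Si](C)(C)C(C)(C)C)c1 | intermediate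
6 | methyl (2Z)-2-[(diethoxyphosphoryl)methyl]-3-[3-(tert-butyldimethylsilyloxy)-4,5-dimethoxyphenyl]prop-2-enoate | COC(=O)/C(CP(=O)(OCC)OCC)=C/c1cc(OC)c(OC)c(O[Si](C)(C)C(C)(C)C)c1 | intermediate
7 | vanillin (4-hydroxy-3-methoxybenzaldehyde) | COc1cc(C=O)ccc1O | starting material
8 | 4-(tert-butyldimethylsilyloxy)-3-methoxybenzaldehyde | COc1cc(C=O)ccc1O[Si](C)(C)C(C)(C)C | intermediate
9 | methyl (2E,3E)-2-{[3-(tert-butyldimethylsilyloxy)-4,5-dimethoxyphenyl]methylidene}-4-[4-(tert-butyldimethylsilyloxy)-3-methoxyphenyl]but-3-enoate | COC(=O)/C(=C/c1cc(O[Si](C)(C)C(C)(C)C)c(OC)c(OC)c1)/C=C/c1ccc(O[Si](C)(C)C(C)(C)C)c(OC)c1 | intermediate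
10 | formaldehyde (charged as paraformaldehyde) | C=O | starting material
11 | methyl (2E)-3-[3-(tert-butyldimethylsilyloxy)-4,5-dimethoxyphenyl]-2-{(4R,5R)-4-[4-(tert-butyldimethylsilyloxy)-3-methoxyphenyl]-1,3-dioxan-5-yl}prop-2-enoate (trans-dioxane) | COC(=O)/C(=C/c1cc(O[Si](C)(C)C(C)(C)C)c(OC)c(OC)c1)[C@@H]1COCO[C@H]1c1ccc(O[Si](C)(C)C(C)(C)C)c(OC)c1 | intermediate
12 | methyl (2E)-2-{(2R)-1-(hydroxymethoxy)-3-[4-(tert-butyldimethylsilyloxy)-3-methoxyphenyl]propan-2-yl}-3-[3-(tert-butyldimethylsilyloxy)-4,5-dimethoxyphenyl]prop-2-enoate (hemiformal ester) | COC(=O)/C(=C/c1cc(O[Si](C)(C)C(C)(C)C)c(OC)c(OC)c1)[C@H](COCO)Cc1ccc(O[Si](C)(C)C(C)(C)C)c(OC)c1 | intermediate (not isolated)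
13 | methyl (2E)-2-{(2R)-1-hydroxy-3-[4-(tert-butyldimethylsilyloxy)-3-methoxyphenyl]propan-2-yl}-3-[3-(tert-butyldimethylsilyloxy)-4,5-dimethoxyphenyl]prop-2-enoate (hydroxy ester) | COC(=O)/C(=C/c1cc(O[Si](C)(C)C(C)(C)C)c(OC)c(OC)c1)[C@H](CO)Cc1ccc(O[Si](C)(C)C(C)(C)C)c(OC)c1 | intermediate (not isolated)
14 | (3E,4R)-3-{[3-(tert-butyldimethylsilyloxy)-4,5-dimethoxyphenyl]methylidene}-4-{[4-(tert-butyldimethylsilyloxy)-3-methoxyphenyl]methyl}oxolan-2-one | COc1cc(C[C@H]2COC(=O)/C2=C/c2cc(O[Si](C)(C)C(C)(C)C)c(OC)c(OC)c2)ccc1O[Si](C)(C)C(C)(C)C | intermediate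
15 | (3E,4R)-3-[(3-hydroxy-4,5-dimethoxyphenyl)methylidene]-4-[(4-hydroxy-3-methoxyphenyl)methyl]oxolan-2-one | COc1cc(C[C@H]2COC(=O)/C2=C/c2cc(O)c(OC)c(OC)c2)ccc1O | target

Total step count: 9.
Longest linear sequence: 8 steps (steps 1, 2, 3, 4, 6, 7, 8, 9, from compound 1); step 5 is the one-step side branch.

Steps most likely to fail

1. Step 7 (the proposed new method). The dienoate may prove too weak a nucleophile, or it may react by another course: C–C bonding at C7, hetero-Diels–Alder addition across the diene, or interception of the developing C7 cation by the ester carbonyl or by ring A. Acid-induced re-ionisation of the benzylic acetal or poor facial discrimination could also lower the enantiopurity.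
Fallback, known chemistry only, setting out from 8 and rejoining the route at 14:
- Wittig reaction of 8 with methyl hydrogen 2-(triphenylphosphoranylidene)succinate (Ph3P=C(CO2Me)CH2CO2H, toluene, rt) should give the Stobbe-type half-ester (3E)-3-(methoxycarbonyl)-4-[4-(TBS-oxy)-3-methoxyphenyl]but-3-enoic acid F1.
- Rhodium-catalysed asymmetric hydrogenation ([Rh(cod)2]BF4 with the antipode of 1,2-bis(2,5-diethylphospholano)benzene that leads to the R acid, H2, MeOH) would set the stereocentre in (3R)-3-(methoxycarbonyl)-4-[4-(TBS-oxy)-3-methoxyphenyl]butanoic acid F2.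
- LiBH4 in THF reduces the ester but not the carboxylate, and acidification closes (4R)-4-{[4-(TBS-oxy)-3-methoxyphenyl]methyl}oxolan-2-one F3.
- Its lithium enolate (LiN(SiMe3)2, THF, −78 °C) adds to aldehyde 2 to give the aldol adduct (3S,4R)-3-{[3-(TBS-oxy)-4,5-dimethoxyphenyl](hydroxy)methyl}-4-{[4-(TBS-oxy)-3-methoxyphenyl]methyl}oxolan-2-one F4 as a mixture of carbinol epimers.
- Mesylation (MeSO2Cl, Et3N, CH2Cl2) to the methanesulfonate (3S,4R)-3-{[3-(TBS-oxy)-4,5-dimethoxyphenyl](methanesulfonyloxy)methyl}-4-{[4-(TBS-oxy)-3-methoxyphenyl]methyl}oxolan-2-one F5 and elimination with DBU should give the E arylidene lactone 14.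
Steps 2 to 4 and 6 to 8 are then not needed.

2. Step 8. The C7 cation may be consumed inside the molecule before hydride arrives. Ring A sits cis to C4 across C3=C6 and can close a six-membered ring by Friedel–Crafts attack. The ester carbonyl can also capture C7. Proton loss from C4 followed by re-protonation would erase the stereocentre.
Fallback, setting out from 8 and rejoining the route at 14; ring A is brought in only after the benzylic oxygen is gone:
- Wittig reaction of 8 with (2-carboxyethyl)triphenylphosphonium bromide (NaN(SiMe3)2, THF) gives (3E)-4-[4-(TBS-oxy)-3-methoxyphenyl]but-3-enoic acid F6, and Me3SiCHN2 in MeOH–toluene gives methyl (3E)-4-[4-(TBS-oxy)-3-methoxyphenyl]but-3-enoate F7.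
- The confined-acid Prins reaction with 10, now on a plain styrene without ring A or a second alkene, should give methyl 2-{(4R,5R)-4-[4-(TBS-oxy)-3-methoxyphenyl]-1,3-dioxan-5-yl}acetate F8. This Prins reaction is itself still untested on a 1,2-disubstituted styrene.
- Hydrogenolysis of the benzylic C–O bond (H2, Pd/C, EtOAc–AcOH) gives methyl (3R)-4-hydroxy-3-{[4-(TBS-oxy)-3-methoxyphenyl]methyl}butanoate F9, which lactonises (TsOH, CH2Cl2) to (4R)-4-{[4-(TBS-oxy)-3-methoxyphenyl]methyl}oxolan-2-one F3.
- Aldol addition of F3 to 2 (aldol adduct F4), mesylation (methanesulfonate F5) and elimination with DBU, as in the fallback to step 7, lead to 14.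

3. Step 2. Addition to the electron-rich aldehyde may stall at low conversion, and the long contact with amine and methanol may slowly strip the aryl silyl ether.
Fallback, setting out from 2 and rejoining the route at 5:
- Wittig reaction of 2 with methyl 2-(triphenylphosphoranylidene)propanoate (toluene, 80 °C) gives methyl (2E)-2-methyl-3-[3-(TBS-oxy)-4,5-dimethoxyphenyl]prop-2-enoate F10.
- Radical allylic bromination (NBS, AIBN, PhCF3, reflux) converts F10 into bromide 5, so steps 2 and 3 are replaced.

Further compounds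
F1 | step 7 | (3E)-3-(methoxycarbonyl)-4-[4-(tert-butyldimethylsilyloxy)-3-methoxyphenyl]but-3-enoic acid | COC(=O)/C(CC(=O)O)=C/c1ccc(O[Si](C)(C)C(C)(C)C)c(OC)c1
F2 | step 7 | (3R)-3-(methoxycarbonyl)-4-[4-(tert-butyldimethylsilyloxy)-3-methoxyphenyl]butanoic acid | COc1cc(C[C@H](CC(=O)O)C(=O)OC)ccc1O[Si](C)(C)C(C)(C)C
F3 | step 7 | (4R)-4-{[4-(tert-butyldimethylsilyloxy)-3-methoxyphenyl]methyl}oxolan-2-one | COc1cc(C[C@H]2COC(=O)C2)ccc1O[Si](C)(C)C(C)(C)C
F4 | step 7 | (3S,4R)-3-{[3-(tert-butyldimethylsilyloxy)-4,5-dimethoxyphenyl](hydroxy)methyl}-4-{[4-(tert-butyldimethylsilyloxy)-3-methoxyphenyl]methyl}oxolan-2-one (carbinol epimers) | COc1cc(C[C@H]2COC(=O)[C@@H]2C(O)c2cc(O[Si](C)(C)C(C)(C)C)c(OC)c(OC)c2)ccc1O[Si](C)(C)C(C)(C)C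
F5 | step 7 | (3S,4R)-3-{[3-(tert-butyldimethylsilyloxy)-4,5-dimethoxyphenyl](methanesulfonyloxy)methyl}-4-{[4-(tert-butyldimethylsilyloxy)-3-methoxyphenyl]methyl}oxolan-2-one | COc1cc(C[C@H]2COC(=O)[C@@H]2C(OS(C)(=O)=O)c2cc(O[Si](C)(C)C(C)(C)C)c(OC)c(OC)c2)ccc1O[Si](C)(C)C(C)(C)C
F6 | step 8 | (3E)-4-[4-(tert-butyldimethylsilyloxy)-3-methoxyphenyl]but-3-enoic acid | OC(=O)C/C=C/c1ccc(O[Si](C)(C)C(C)(C)C)c(OC)c1
F7 | step 8 | methyl (3E)-4-[4-(tert-butyldimethylsilyloxy)-3-methoxyphenyl]but-3-enoate | COC(=O)C/C=C/c1ccc(O[Si](C)(C)C(C)(C)C)c(OC)c1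
F8 | step 8 | methyl 2-{(4R,5R)-4-[4-(tert-butyldimethylsilyloxy)-3-methoxyphenyl]-1,3-dioxan-5-yl}acetate | COC(=O)C[C@@H]1COCO[C@H]1c1ccc(O[Si](C)(C)C(C)(C)C)c(OC)c1
F9 | step 8 | methyl (3R)-4-hydroxy-3-{[4-(tert-butyldimethylsilyloxy)-3-methoxyphenyl]methyl}butanoate | COC(=O)C[C@H](CO)Cc1ccc(O[Si](C)(C)C(C)(C)C)c(OC)c1
F10 | step 2 | methyl (2E)-2-methyl-3-[3-(tert-butyldimethylsilyloxy)-4,5-dimethoxyphenyl]prop-2-enoate | COC(=O)/C(C)=C/c1cc(OC)c(OC)c(O[Si](C)(C)C(C)(C)C)c1
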